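**Retrosynthetic overview**

1. Target 23 is an isoflavone whose ring C (O1, C2, C3, C4, C4a, C8a) is a vinylogous ester. C3, which bears ring B, is the β-carbon of an arylacetaldehyde enamine; C4 and O1 are the carboxyl carbon and the ortho oxygen of a ring A salicylic acid.
2. The key disconnections C3-C4 and O1-C2 divide 23 into acid chloride 12 (ring A with the C6 chain) and enamine 18 (ring B plus C2 and C3). Ring C is the only ring made; rings A and B are bought.
3. 12 comes from 3,5-bis(benzyloxy)phenol 1. Lithiation between the two benzyloxy groups puts the chain para to the phenol oxygen (prenylation, then hydration); ortho-formylation and oxidation add the carboxyl carbon. The one unbenzylated ortho oxygen must then become O1, so the chain ends at C6.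
4. 18 comes from 2,4-dihydroxybenzaldehyde 13 by benzylation, one-carbon Wittig homologation, hydrolysis and condensation with morpholine 17.
5. After the union, hydrogenolysis of the four benzyl ethers and saponification of the tertiary acetate give 23, which has no stereocenter.

Key step: step 13

Assumption: the target is read from its SMILES as luteone hydrate (5,7,2',4'-tetrahydroxy-6-(3-hydroxy-3-methylbutyl)isoflavone, achiral), and 3,5-bis(benzyloxy)phenol is taken as a purchasable compound whose free hydroxyl is already the oxygen that becomes O1.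

**Route**

Step 1
Reactants: 1 3,5-bis(benzyloxy)phenol
Product: 2 [3,5-bis(benzyloxy)phenoxy]triisopropylsilane
Conditions: TIPSCl (1.2 equiv), imidazole (2.5 equiv), DMF, rt
Reagents that add atoms: chlorotriisopropylsilane, CC(C)[Si](Cl)(C(C)C)C(C)C
Why: Silylation of the only free hydroxyl masks the acidic phenol, and the bulky silyl group keeps the lithiation of step 2 away from its own ortho positions.

Step 2
Reactants: 2 [3,5-bis(benzyloxy)phenoxy]triisopropylsilane; 3 prenyl bromide (1-bromo-3-methylbut-2-ene)
Product: 5 1,3-bis(benzyloxy)-2-(3-methylbut-2-en-1-yl)-5-(triisopropylsilyloxy)benzene, via aryllithium 4 (not isolated)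
Conditions: n-BuLi (1.2 equiv), THF, 0 °C, 1 h; then CuBr·SMe2 (10 mol%), 3 (1.5 equiv), −78 °C to rt
Reagents that add atoms: none
Why: Directed ortho-metalation should take place at the one C-H flanked by two benzyloxy groups, whose oxygens both coordinate lithium, and the aryllithium is then allylated at the primary carbon of prenyl bromide under copper catalysis (SN2 allylation), which places the five-carbon chain para to the silyl ether.

Step 3
Reactants: 5 1,3-bis(benzyloxy)-2-(3-methylbut-2-en-1-yl)-5-(triisopropylsilyloxy)benzene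
Product: 6 4-[2,6-bis(benzyloxy)-4-(triisopropylsilyloxy)phenyl]-2-methylbutan-2-ol
Conditions: Co(acac)2 (20 mol%), PhSiH3 (2.5 equiv), O2 (1 atm), THF/i-PrOH, rt; aq. Na2S2O3 work-up
Reagents that add atoms: dioxygen, O=O
Why: Mukaiyama hydration (hydrogen-atom transfer from a cobalt hydride to the trisubstituted alkene, capture of the tertiary radical by O2 and reduction by the silane) should give the Markovnikov tertiary alcohol without acid and without touching benzyl or silyl ethers; no stereocenter arises.

Step 4
Reactants: 6 4-[2,6-bis(benzyloxy)-4-(triisopropylsilyloxy)phenyl]-2-methylbutan-2-ol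
Product: 7 3,5-bis(benzyloxy)-4-(3-hydroxy-3-methylbutyl)phenol
Conditions: TBAF (1.1 equiv), THF, 0 °C; aq. NH4Cl
Reagents that add atoms: none
Why: Fluoride-driven desilylation cleaves the aryl silyl ether within minutes and leaves the benzyl ethers and the tertiary alcohol alone, which frees a phenol whose two ortho positions are equivalent.

Step 5
Reactants: 7 3,5-bis(benzyloxy)-4-(3-hydroxy-3-methylbutyl)phenol
Product: 9 2,4-bis(benzyloxy)-6-hydroxy-3-(3-hydroxy-3-methylbutyl)benzaldehyde, via salicyl alcohol 8 (not isolated)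
Conditions: MgCl2 (3 equiv), Et3N (6 equiv), (CH2O)n (7 equiv), MeCN, reflux; 1 M HCl work-up
Reagents that add atoms: paraformaldehyde (as formaldehyde), C=O
Why: In the Casnati-Skattebøl ortho-formylation the magnesium phenoxide delivers formaldehyde only ortho to the phenol oxygen and a second formaldehyde oxidises the benzylic alkoxide by hydride transfer, so the carbonyl carbon enters between the free hydroxyl and a benzyl ether, and the equivalence of the two ortho positions allows only one product.

Step 6
Reactants: 9 2,4-bis(benzyloxy)-6-hydroxy-3-(3-hydroxy-3-methylbutyl)benzaldehyde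
Product: 10 6-acetoxy-3-(3-acetoxy-3-methylbutyl)-2,4-bis(benzyloxy)benzaldehyde
Conditions: Ac2O (4 equiv), Et3N (5 equiv), DMAP (0.3 equiv), CH2Cl2, rt, 24 h
Reagents that add atoms: acetic anhydride, CC(=O)OC(C)=O
Why: DMAP-catalysed acetylation esterifies the phenol quickly and the tertiary alcohol more slowly, which masks the tertiary hydroxyl against the chlorinating agent of step 8 and turns the phenol into the latent nucleophile of the key step.

Step 7
Reactants: 10 6-acetoxy-3-(3-acetoxy-3-methylbutyl)-2,4-bis(benzyloxy)benzaldehyde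
Product: 11 6-acetoxy-3-(3-acetoxy-3-methylbutyl)-2,4-bis(benzyloxy)benzoic acid
Conditions: NaClO2 (3 equiv), NaH2PO4 (4 equiv), 2-methylbut-2-ene (20 equiv), t-BuOH/THF/H2O, 0 °C to rt
Reagents that add atoms: sodium chlorite, [Na+].[O-]Cl=O
Why: Pinnick oxidation at pH 3-4 should convert the hindered aryl aldehyde into the acid without hydrolysing the aryl acetate, and the large excess of 2-methylbut-2-ene removes hypochlorous acid before it can chlorinate the electron-rich ring.

Step 8
Reactants: 11 6-acetoxy-3-(3-acetoxy-3-methylbutyl)-2,4-bis(benzyloxy)benzoic acid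
Product: 12 6-acetoxy-3-(3-acetoxy-3-methylbutyl)-2,4-bis(benzyloxy)benzoyl chloride
Conditions: 1-chloro-N,N,2-trimethylprop-1-en-1-amine (1.1 equiv), CH2Cl2, 0 °C to rt; volatiles removed, used crude
Reagents that add atoms: 1-chloro-N,N,2-trimethylprop-1-en-1-amine, CC(C)=C(Cl)N(C)C
Why: The α-chloroenamine converts the acid into the acid chloride under neutral conditions with an amide as the only by-product, so neither the acetates nor the benzyl ethers meet HCl.

Step 9
Reactants: 13 2,4-dihydroxybenzaldehyde
Product: 14 2,4-bis(benzyloxy)benzaldehyde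
Conditions: BnBr (2.3 equiv), K2CO3 (3 equiv), DMF, 60 °C
Reagents that add atoms: benzyl bromide, BrCc1ccccc1
Why: In this Williamson ether synthesis the 4-hydroxyl reacts first and the hydrogen-bonded 2-hydroxyl follows at 60 °C with excess benzyl bromide.

Step 10
Reactants: 14 2,4-bis(benzyloxy)benzaldehyde
Product: 15 2,4-bis(benzyloxy)-1-(2-methoxyethenyl)benzene (E/Z mixture)
Conditions: MeOCH2PPh3Cl (1.5 equiv), KOtBu (1.45 equiv), THF, 0 °C to rt
Reagents that add atoms: (methoxymethyl)triphenylphosphonium chloride, COC[P+](c1ccccc1)(c1ccccc1)c1ccccc1.[Cl-]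
Why: Wittig methoxymethylenation with the non-stabilised ylide adds the one carbon that becomes C2 of the isoflavone, and the E/Z mixture is of no consequence because both isomers hydrolyse to the same aldehyde.

Step 11
Reactants: 15 2,4-bis(benzyloxy)-1-(2-methoxyethenyl)benzene
Product: 16 2-[2,4-bis(benzyloxy)phenyl]acetaldehyde
Conditions: 2 M aq. HCl, THF, rt; used crude at once
Reagents that add atoms: water, O
Why: Acid-catalysed enol ether hydrolysis (protonation at the benzylic carbon, then loss of methanol from the hemiacetal) should give the arylacetaldehyde, which is carried on without storage because it self-condenses on standing.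

Step 12
Reactants: 16 2-[2,4-bis(benzyloxy)phenyl]acetaldehyde; 17 morpholine
Product: 18 (E)-4-{2-[2,4-bis(benzyloxy)phenyl]ethenyl}morpholine
Conditions: 17 (1.1 equiv), 4 Å molecular sieves, toluene, rt; evaporation under high vacuum to remove free amine
Reagents that add atoms: none
Why: Condensation of the aldehyde with a secondary amine over molecular sieves gives the enamine, and the E isomer, conjugated with the electron-rich arene and free of allylic strain, is the thermodynamic product.

Step 13
Reactants: 12 6-acetoxy-3-(3-acetoxy-3-methylbutyl)-2,4-bis(benzyloxy)benzoyl chloride; 18 (E)-4-{2-[2,4-bis(benzyloxy)phenyl]ethenyl}morpholine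
Product: 21 6-(3-acetoxy-3-methylbutyl)-5,7-bis(benzyloxy)-3-[2,4-bis(benzyloxy)phenyl]-4H-chromen-4-one, via acetoxy enaminone 19 (not isolated), via hydroxy enaminone 20 (not isolated)
Conditions: 18 (1.2 equiv), Et3N (1.5 equiv), CH2Cl2, 0 °C to 40 °C; then morpholine 17 (0.3 equiv), 40 °C; aq. citric acid work-up
Reagents that add atoms: none
Why: The β-carbon of the enamine, the one that carries ring B, attacks the aroyl chloride and Et3N takes the proton from that carbon, which forms the C3-C4 bond and gives the push-pull enaminone 19; acylation on nitrogen gives an acylammonium salt that reverts, so only the C-acylated, conjugated product accumulates. No amine is free at this point, so a small charge of morpholine is added to start a chain: it takes the phenolic acetyl group as 4-acetylmorpholine and frees phenol 20, and every ring closure then returns one morpholine that unmasks the next molecule. Ring C closes by 6-endo-trig conjugate addition of the phenol oxygen to the aminomethylene carbon and β-elimination of morpholine (addition-elimination at a vinylogous amide), which forms the O1-C2 bond. The closest known chemistry is the Stork acylation of enamines with O-acetylsalicyloyl chlorides to give chromones, together with the ring closure of 2-hydroxyaryl enaminones to chromones and isoflavones. No stereocenter is created. The step needs attack at a carbonyl flanked by two ortho substituents, closure through the oxygen para to the chain and survival of the tertiary acetate: warming with the electron-rich enamine in slight excess serves the first, the benzyl ether on the other ortho oxygen secures the second, and the low reactivity of a tertiary alkyl acetate toward amines the third.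

Step 14
Reactants: 21 6-(3-acetoxy-3-methylbutyl)-5,7-bis(benzyloxy)-3-[2,4-bis(benzyloxy)phenyl]-4H-chromen-4-one
Product: 22 6-(3-acetoxy-3-methylbutyl)-3-(2,4-dihydroxyphenyl)-5,7-dihydroxy-4H-chromen-4-one
Conditions: H2 (1 atm), 10% Pd/C, EtOAc/MeOH, rt; stopped when uptake for four benzyl groups ends
Reagents that add atoms: none
Why: Catalytic hydrogenolysis should cleave the four aryl benzyl ethers much faster than it reduces the C2-C3 double bond of the vinylogous ester, and the tertiary acetate is inert to hydrogen.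

Step 15
Reactants: 22 6-(3-acetoxy-3-methylbutyl)-3-(2,4-dihydroxyphenyl)-5,7-dihydroxy-4H-chromen-4-one
Product: 23 luteone hydrate, 3-(2,4-dihydroxyphenyl)-5,7-dihydroxy-6-(3-hydroxy-3-methylbutyl)-4H-chromen-4-one
Conditions: LiOH·H2O (10 equiv), degassed MeOH/H2O, argon, rt; then aq. NaH2PO4 to pH 5-6
Reagents that add atoms: none
Why: Saponification by acyl-oxygen cleavage frees the tertiary alcohol at room temperature, the polyphenolate form of the isoflavone is a poor electrophile at C2 and should resist ring opening, and acidification only to pH 5-6 avoids acid-induced cyclisation of the tertiary alcohol onto a neighbouring phenol.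

**Compound list**

1 | 3,5-bis(benzyloxy)phenol | Oc1cc(OCc2ccccc2)cc(OCc2ccccc2)c1 | starting material
2 | [3,5-bis(benzyloxy)phenoxy]triisopropylsilane | CC(C)[Si](Oc1cc(OCc2ccccc2)cc(OCc2ccccc2)c1)(C(C)C)C(C)C | intermediate
3 | prenyl bromide (1-bromo-3-methylbut-2-ene) | CC(C)=CCBr | starting material
4 | [2,6-bis(benzyloxy)-4-(triisopropylsilyloxy)phenyl]lithium | [Li]c1c(OCc2ccccc2)cc(O[Si](C(C)C)(C(C)C)C(C)C)cc1OCc1ccccc1 | intermediate (not isolated)
5 | 1,3-bis(benzyloxy)-2-(3-methylbut-2-en-1-yl)-5-(triisopropylsilyloxy)benzene | CC(C)=CCc1c(OCc2ccccc2)cc(O[Si](C(C)C)(C(C)C)C(C)C)cc1OCc1ccccc1 | intermediate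
6 | 4-[2,6-bis(benzyloxy)-4-(triisopropylsilyloxy)phenyl]-2-methylbutan-2-ol | CC(C)(O)CCc1c(OCc2ccccc2)cc(O[Si](C(C)C)(C(C)C)C(C)C)cc1OCc1ccccc1 | intermediate
7 | 3,5-bis(benzyloxy)-4-(3-hydroxy-3-methylbutyl)phenol | CC(C)(O)CCc1c(OCc2ccccc2)cc(O)cc1OCc1ccccc1 | intermediate
8 | 3,5-bis(benzyloxy)-4-(3-hydroxy-3-methylbutyl)-2-(hydroxymethyl)phenol (formed as its magnesium alkoxide) | CC(C)(O)CCc1c(OCc2ccccc2)cc(O)c(CO)c1OCc1ccccc1 | intermediate (not isolated)
9 | 2,4-bis(benzyloxy)-6-hydroxy-3-(3-hydroxy-3-methylbutyl)benzaldehyde | CC(C)(O)CCc1c(OCc2ccccc2)cc(O)c(C=O)c1OCc1ccccc1 | intermediate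
10 | 6-acetoxy-3-(3-acetoxy-3-methylbutyl)-2,4-bis(benzyloxy)benzaldehyde | CC(C)(OC(C)=O)CCc1c(OCc2ccccc2)cc(OC(C)=O)c(C=O)c1OCc1ccccc1 | intermediate
11 | 6-acetoxy-3-(3-acetoxy-3-methylbutyl)-2,4-bis(benzyloxy)benzoic acid | CC(C)(OC(C)=O)CCc1c(OCc2ccccc2)cc(OC(C)=O)c(C(=O)O)c1OCc1ccccc1 | intermediate
12 | 6-acetoxy-3-(3-acetoxy-3-methylbutyl)-2,4-bis(benzyloxy)benzoyl chloride | CC(C)(OC(C)=O)CCc1c(OCc2ccccc2)cc(OC(C)=O)c(C(=O)Cl)c1OCc1ccccc1 | intermediate
13 | 2,4-dihydroxybenzaldehyde | O=Cc1ccc(O)cc1O | starting material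
14 | 2,4-bis(benzyloxy)benzaldehyde | O=Cc1ccc(OCc2ccccc2)cc1OCc1ccccc1 | intermediate
15 | 2,4-bis(benzyloxy)-1-(2-methoxyethenyl)benzene (E/Z mixture, no configuration assigned) | COC=Cc1ccc(OCc2ccccc2)cc1OCc1ccccc1 | intermediate
16 | 2-[2,4-bis(benzyloxy)phenyl]acetaldehyde | O=CCc1ccc(OCc2ccccc2)cc1OCc1ccccc1 | intermediate
17 | morpholine | C1COCCN1 | starting material
18 | (E)-4-{2-[2,4-bis(benzyloxy)phenyl]ethenyl}morpholine | C1COCCN1/C=C/c1ccc(OCc2ccccc2)cc1OCc1ccccc1 | intermediate
19 | 1-[6-acetoxy-3-(3-acetoxy-3-methylbutyl)-2,4-bis(benzyloxy)phenyl]-2-[2,4-bis(benzyloxy)phenyl]-3-(morpholin-4-yl)prop-2-en-1-one (C=C geometry not fixed) | CC(C)(OC(C)=O)CCc1c(OCc2ccccc2)cc(OC(C)=O)c(C(=O)C(=CN2CCOCC2)c2ccc(OCc3ccccc3)cc2OCc2ccccc2)c1OCc1ccccc1 | intermediate (not isolated)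
20 | 1-[3-(3-acetoxy-3-methylbutyl)-2,4-bis(benzyloxy)-6-hydroxyphenyl]-2-[2,4-bis(benzyloxy)phenyl]-3-(morpholin-4-yl)prop-2-en-1-one (C=C geometry not fixed) | CC(C)(OC(C)=O)CCc1c(OCc2ccccc2)cc(O)c(C(=O)C(=CN2CCOCC2)c2ccc(OCc3ccccc3)cc2OCc2ccccc2)c1OCc1ccccc1 | intermediate (not isolated)
21 | 6-(3-acetoxy-3-methylbutyl)-5,7-bis(benzyloxy)-3-[2,4-bis(benzyloxy)phenyl]-4H-chromen-4-one | CC(C)(OC(C)=O)CCc1c(OCc2ccccc2)cc2occ(-c3ccc(OCc4ccccc4)cc3OCc3ccccc3)c(=O)c2c1OCc1ccccc1 | intermediate
22 | 6-(3-acetoxy-3-methylbutyl)-3-(2,4-dihydroxyphenyl)-5,7-dihydroxy-4H-chromen-4-one | CC(C)(OC(C)=O)CCc1c(O)cc2occ(-c3ccc(O)cc3O)c(=O)c2c1O | intermediate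
23 | luteone hydrate, 3-(2,4-dihydroxyphenyl)-5,7-dihydroxy-6-(3-hydroxy-3-methylbutyl)-4H-chromen-4-one | CC(C)(O)CCc1c(O)cc2occ(-c3ccc(O)cc3O)c(=O)c2c1O | target

**Step count and risks**

Total step count: 15. Longest linear sequence: 11 steps (steps 1 to 8, then 13 to 15).

Steps most likely to fail:

1. Step 13. C-acylation at the doubly ortho-substituted carbonyl may be so slow that hydrolysis of the acid chloride, amide formation with traces of free amine or self-condensation of the enamine overtake it. The fallback builds ring C first and attaches ring B by cross-coupling; it sets out from 12 and comes back at 21. Acyl Sonogashira coupling of 12 with ethynyltrimethylsilane (PdCl2(PPh3)2, CuI, Et3N, THF, rt) should give 1-[6-acetoxy-3-(3-acetoxy-3-methylbutyl)-2,4-bis(benzyloxy)phenyl]-3-(trimethylsilyl)prop-2-yn-1-one F1. Dimethylamine in MeOH/THF should remove the silyl group, add to the ynone and cleave the aryl acetate, giving (E)-1-[3-(3-acetoxy-3-methylbutyl)-2,4-bis(benzyloxy)-6-hydroxyphenyl]-3-(dimethylamino)prop-2-en-1-one F2. Iodine in CHCl3 should close ring C with loss of dimethylamine to give 6-(3-acetoxy-3-methylbutyl)-5,7-bis(benzyloxy)-3-iodo-4H-chromen-4-one F3. Suzuki-Miyaura coupling of F3 with purchased 2,4-bis(benzyloxy)phenylboronic acid (Pd(PPh3)4, aq. Na2CO3, DME, 80 °C) would then give 21.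

2. Step 2. Deprotonation at a benzylic CH2 of a benzyl ether, followed by [1,2]-Wittig rearrangement, may compete with ring lithiation, and the allylation may take place in part at the tertiary end of the prenyl unit. The fallback builds the chain from an aldehyde carbon; it sets out from 1 and comes back at 6. Vilsmeier-Haack formylation of 1 (POCl3, DMF; aq. NaOAc) should go mainly para to the hydroxyl and give 2,6-bis(benzyloxy)-4-hydroxybenzaldehyde F4, separable from the hydrogen-bonded ortho isomer. Silylation (TIPSCl, imidazole) would give 2,6-bis(benzyloxy)-4-(triisopropylsilyloxy)benzaldehyde F5. Horner-Wadsworth-Emmons reaction with dimethyl (2-oxopropyl)phosphonate (NaH, THF) would give (E)-4-[2,6-bis(benzyloxy)-4-(triisopropylsilyloxy)phenyl]but-3-en-2-one F6. Conjugate reduction with [(Ph3P)CuH]6 in toluene would spare the benzyl ethers and give 4-[2,6-bis(benzyloxy)-4-(triisopropylsilyloxy)phenyl]butan-2-one F7. MeMgBr in THF at 0 °C would then give 6.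

3. Step 11. The electron-rich arylacetaldehyde may be lost to acid-promoted aldol self-condensation and air oxidation before it is converted into the enamine. The fallback reaches the enamine without a free aldehyde; it sets out from 14 and comes back at 18. 4-[(Diphenylphosphoryl)methyl]morpholine F8 would be made from morpholine 17, paraformaldehyde and diphenylphosphine oxide (phospha-Mannich condensation). It would be lithiated (n-BuLi, THF, −78 °C) and added to 14 to give 1-[2,4-bis(benzyloxy)phenyl]-2-(diphenylphosphoryl)-2-(morpholin-4-yl)ethanol F9 as a mixture of diastereomers. KOtBu in THF would then expel diphenylphosphinate (Horner-Wittig elimination) to give 18; any Z isomer should equilibrate to E through the iminium ion with a trace of acid, and both are acylated at the same carbon.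

**Further compounds**

F1 | step 13 | 1-[6-acetoxy-3-(3-acetoxy-3-methylbutyl)-2,4-bis(benzyloxy)phenyl]-3-(trimethylsilyl)prop-2-yn-1-one | CC(C)(OC(C)=O)CCc1c(OCc2ccccc2)cc(OC(C)=O)c(C(=O)C#C[Si](C)(C)C)c1OCc1ccccc1
F2 | step 13 | (E)-1-[3-(3-acetoxy-3-methylbutyl)-2,4-bis(benzyloxy)-6-hydroxyphenyl]-3-(dimethylamino)prop-2-en-1-one | CC(C)(OC(C)=O)CCc1c(OCc2ccccc2)cc(O)c(C(=O)/C=C/N(C)C)c1OCc1ccccc1
F3 | step 13 | 6-(3-acetoxy-3-methylbutyl)-5,7-bis(benzyloxy)-3-iodo-4H-chromen-4-one | CC(C)(OC(C)=O)CCc1c(OCc2ccccc2)cc2occ(I)c(=O)c2c1OCc1ccccc1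
F4 | step 2 | 2,6-bis(benzyloxy)-4-hydroxybenzaldehyde | O=Cc1c(OCc2ccccc2)cc(O)cc1OCc1ccccc1
F5 | step 2 | 2,6-bis(benzyloxy)-4-(triisopropylsilyloxy)benzaldehyde | O=Cc1c(OCc2ccccc2)cc(O[Si](C(C)C)(C(C)C)C(C)C)cc1OCc1ccccc1
F6 | step 2 | (E)-4-[2,6-bis(benzyloxy)-4-(triisopropylsilyloxy)phenyl]but-3-en-2-one | CC(=O)/C=C/c1c(OCc2ccccc2)cc(O[Si](C(C)C)(C(C)C)C(C)C)cc1OCc1ccccc1
F7 | step 2 | 4-[2,6-bis(benzyloxy)-4-(triisopropylsilyloxy)phenyl]butan-2-one | CC(=O)CCc1c(OCc2ccccc2)cc(O[Si](C(C)C)(C(C)C)C(C)C)cc1OCc1ccccc1
F8 | step 11 | 4-[(diphenylphosphoryl)methyl]morpholine | O=P(CN1CCOCC1)(c1ccccc1)c1ccccc1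
F9 | step 11 | 1-[2,4-bis(benzyloxy)phenyl]-2-(diphenylphosphoryl)-2-(morpholin-4-yl)ethanol (mixture of diastereomers) | OC(c1ccc(OCc2ccccc2)cc1OCc1ccccc1)C(N1CCOCC1)P(=O)(c1ccccc1)c1ccccc1
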